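**Plan**

- Labels: isochromanone C1 (lactone C=O), O2, C3, C4, C4a–C8a; the C4 side chain is Ca(CO2Me)=CbH–C3'O2H.
- Enabling feature: C3' and C3 are 1,5-related through Cb=Ca–C4. A C3–C3' bond therefore gives a cyclopentenone ring (C3' ketone, Cb=Ca, C4, C3) in which the E alkene is a ring alkene and the future free acid is the only ketone.
- Retrosynthetic cuts, in order: the three aryl O–Me bonds; the lactone bond O2–C1; the C3–O bond, with C3–C3' re-joined; C4–Ca of the five-membered ring; C3=C4, leading to an aryl aldehyde and a fumaroyl keto ester.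
- Forward order: arene (bought) → open-chain dienone → temporary five-membered carbocycle by 4π closure → C3 hydroxylation → ring cut at C3–C3' → six-membered lactone ring → free phenols.
- Stereochemistry: C4 from the chiral copper bisoxazoline catalyst (sense of conrotation); C3 by equilibration to the trans lactone; alkene geometry inherited from the ring.

Key step: step 6

Remarks on the chemistry (assumptions):
- The (S,S) ligand is taken to favour the conrotation that gives (5R)-11; if the first run shows the opposite sense, the equally available (R,R) ligand is used and nothing else changes.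
- Compound 3 is drawn as its lactol; it reacts in step 2 through the open formyl carboxylate.

**Route**

Step 1
Reactants: 1 2,4,5-trimethoxybenzoic acid
Product: 3 3-hydroxy-4,5,7-trimethoxy-2-benzofuran-1(3H)-one (lactol form of 2-formyl-3,4,6-trimethoxybenzoic acid), via dilithiated benzoate 2 (not isolated)
Conditions: s-BuLi (2.2 equiv), TMEDA (2.2 equiv), THF, −78 °C; DMF, −78 °C to rt; aq. HCl
Reagents that add atoms: N,N-dimethylformamide, CN(C)C=O
Why: Carboxylate-directed ortho-lithiation (directed ortho metalation of an unprotected benzoic acid): the lithium carboxylate holds the s-BuLi/TMEDA aggregate next to C6–H, the only ortho hydrogen and one also acidified by the adjacent 5-methoxy group, and DMF formylates the aryllithium.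

Step 2
Reactants: 3 3-hydroxy-4,5,7-trimethoxy-2-benzofuran-1(3H)-one
Product: 4 methyl 2-formyl-3,4,6-trimethoxybenzoate
Conditions: MeI, K2CO3, DMF, rt
Reagents that add atoms: iodomethane, CI
Why: SN2 O-methylation of the carboxylate under basic conditions should trap the open formyl acid as the normal methyl ester, as is usual for 2-formylbenzoic acids (pseudo-esters arise under acid catalysis).

Step 3
Reactants: 5 monomethyl fumarate; 6 Meldrum's acid
Product: 8 methyl (2E)-4-(2,2-dimethyl-4,6-dioxo-1,3-dioxan-5-ylidene)-4-hydroxybut-2-enoate (acyl Meldrum's acid in its enol form), via methyl fumaroyl chloride 7 (not isolated)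
Conditions: (COCl)2, DMF (cat.), CH2Cl2, 0 °C to rt, evaporate; then 6, pyridine, CH2Cl2, 0 °C; aq. HCl wash
Reagents that add atoms: none
Why: Acid chloride formation followed by C-acylation of Meldrum's acid should give the hydrogen-bonded enol of the acyl Meldrum's acid, a standard entry to beta-keto esters.

Step 4
Reactants: 8 acyl Meldrum's acid
Product: 9 dimethyl (2E)-4-oxohex-2-enedioate
Conditions: MeOH, reflux
Reagents that add atoms: methanol, CO
Why: Thermal alcoholysis of an acyl Meldrum's acid (through the acylketene, with loss of acetone and CO2) should deliver the beta-keto ester, which is used at once because it is both a Michael donor and a Michael acceptor.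

Step 5
Reactants: 4 methyl 2-formyl-3,4,6-trimethoxybenzoate; 9 dimethyl (2E)-4-oxohex-2-enedioate
Product: 10 dimethyl (2E,5Z)-4-oxo-5-{[2,3,5-trimethoxy-6-(methoxycarbonyl)phenyl]methylidene}hex-2-enedioate
Conditions: TiCl4 (2 equiv), pyridine (4 equiv), THF, 0 °C to rt
Reagents that add atoms: none
Why: Knoevenagel condensation in its TiCl4/pyridine variant for hindered aldehydes: the titanium enolate of 9 (in that form no longer a Michael acceptor) adds to the activated aldehyde and pyridine eliminates the titanium aldolate; a 5E isomer need not be removed because the arylidene isomers interconvert under the Lewis acid of step 6.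

Step 6
Reactants: 10 dienone
Product: 11 dimethyl (1S,5R)-2-oxo-5-[2,3,5-trimethoxy-6-(methoxycarbonyl)phenyl]cyclopent-3-ene-1,4-dicarboxylate
Conditions: Cu(SbF6)2 (20 mol %), (S,S)-t-Bu-box [2,2'-(propane-2,2-diyl)bis((4S)-4-tert-butyl-4,5-dihydrooxazole), 22 mol %], (CF3)2CHOH (1 equiv), CH2Cl2, 0 °C to rt
Reagents that add atoms: none
Why: The ketone and the neighbouring ester carbonyl of 10 chelate the cationic divalent copper centre, which turns the cross-conjugated dienone into a metal-bound pentadienyl cation; a thermally allowed conrotatory 4π electrocyclisation then joins C4 to Ca and closes the five-membered carbocycle C3', Cb, Ca, C4, C3. The oxyallyl cation so formed is a copper enolate on the C3 (ester) side and a cation at Cb, so loss of the acidic Ca–H should give only the Ca=Cb enone, and protonation of the enolate at C3 settles trans to the aryl group by equilibration of the beta-keto ester. The closest known reaction type is the Lewis-acid-catalysed Nazarov cyclisation of 2-alkoxycarbonyl divinyl ketones, made enantioselective by chiral copper bisoxazoline complexes. The C4 stereocentre is set by torquoselectivity: the C2-symmetric ligand shields one sense of conrotation of the chelated helical cation (catalyst control), with the aryl group in the outside position of its terminus. The step needs regioselective proton loss and enough reactivity despite the electron-poor second vinyl arm; the C3 ester secures the first, and for the second the terminal ester destabilises the open pentadienyl cation more than the oxyallyl cation, while the weakly coordinating SbF6 counterions keep the metal strongly Lewis acidic. Arylidene E/Z isomers should converge because they interconvert in the chelate and only the aryl-outside isomer can close.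

Step 7
Reactants: 11 cyclopentenone keto ester
Product: 12 dimethyl (1S,5R)-1-hydroxy-2-oxo-5-[2,3,5-trimethoxy-6-(methoxycarbonyl)phenyl]cyclopent-3-ene-1,4-dicarboxylate
Conditions: DMDO (1.2 equiv, acetone solution), Ni(acac)2 (5 mol %), CH2Cl2, 0 °C
Reagents that add atoms: dimethyldioxirane, CC1(C)OO1
Why: Electrophilic alpha-hydroxylation of a beta-keto ester by a dioxirane through its nickel enolate, on the face opposite the aryl group; the quaternary carbinol stops enolisation (and any cyclopentadienol pathway that could scramble C4), and its configuration does not matter because C3 is planarised in step 8.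

Step 8
Reactants: 12 hydroxy keto ester
Product: 13 (2E,4R)-5-hydroxy-6-methoxy-3-(methoxycarbonyl)-6-oxo-4-[2,3,5-trimethoxy-6-(methoxycarbonyl)phenyl]hex-2-enoic acid (both C5 epimers)
Conditions: LiOH·H2O (1.2 equiv), THF/H2O, 0 °C; then 1 M HCl to pH 2–3
Reagents that add atoms: lithium hydroxide, [Li+].[OH-]
Why: Retro-Claisen cleavage: hydroxide adds to the non-enolisable ring ketone, activated by the alpha-hydroxy and alpha-ester groups, and the adduct expels the ester-stabilised C3 carbanion, so that C3' becomes the carboxylate (cis to C4 on the alkene, as in the ring) while the methyl esters should react far more slowly at 0 °C.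

Step 9
Reactants: 13 seco hydroxy acid
Product: 15 (2E)-4-methoxy-4-oxo-3-[(3S,4R)-5,6,8-trimethoxy-3-(methoxycarbonyl)-1-oxo-3,4-dihydro-1H-isochromen-4-yl]but-2-enoic acid (trans lactone acid), via cis lactone acid 14 (not isolated)
Conditions: DBU (2.5 equiv), MeCN, rt to 40 °C; then 1 M HCl
Reagents that add atoms: none
Why: Base-mediated lactonisation by intramolecular transesterification and C3 epimerisation through the lactone enolate, both under thermodynamic control: the C3 alkoxide should end on the twisted aryl ester as the benzo-fused six-membered lactone (closure onto the acrylate ester, deactivated by the neighbouring carboxylate, is reversible through the released methanol), and the trans isomer should prevail because the peri 5-methoxy group forces the C4 side chain pseudo-axial with the C3 ester anti to it, as in the known cis-to-trans epimerisation of 3,4-disubstituted isochromanones; the carboxylate form of the side chain guards C4–H against deprotonation.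

Step 10
Reactants: 15 trans lactone acid
Product: 16 (2E)-4-methoxy-4-oxo-3-[(3S,4R)-5,6,8-trihydroxy-3-(methoxycarbonyl)-1-oxo-3,4-dihydro-1H-isochromen-4-yl]but-2-enoic acid (CNP0546035.1)
Conditions: BBr3 (8 equiv), CH2Cl2, −78 to 0 °C; H2O, 0 °C, work-up under argon
Reagents that add atoms: none
Why: Lewis-acid cleavage of aryl methyl ethers by BBr3: the peri 8-methoxy and the vicinal 5,6-dimethoxy groups should cleave through chelated aryloxyboranes at or below 0 °C, where the methyl esters, the lactone and the acid (as acyloxyborane, released on hydrolysis) are expected to survive.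

**Compound list**

1 | 2,4,5-trimethoxybenzoic acid | COc1cc(OC)c(C(=O)O)cc1OC | starting material
2 | lithium 6-lithio-2,4,5-trimethoxybenzoate (dilithiated benzoate) | [Li]c1c(C(=O)O[Li])c(OC)cc(OC)c1OC | intermediate (not isolated)
3 | 3-hydroxy-4,5,7-trimethoxy-2-benzofuran-1(3H)-one (lactol form of 2-formyl-3,4,6-trimethoxybenzoic acid) | O=C1OC(O)c2c(OC)c(OC)cc(OC)c12 | intermediate
4 | methyl 2-formyl-3,4,6-trimethoxybenzoate | COC(=O)c1c(C=O)c(OC)c(OC)cc1OC | intermediate
5 | monomethyl fumarate | COC(=O)/C=C/C(=O)O | starting material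
6 | Meldrum's acid (2,2-dimethyl-1,3-dioxane-4,6-dione) | CC1(C)OC(=O)CC(=O)O1 | starting material
7 | methyl (2E)-4-chloro-4-oxobut-2-enoate (methyl fumaroyl chloride) | COC(=O)/C=C/C(=O)Cl | intermediate (not isolated)
8 | methyl (2E)-4-(2,2-dimethyl-4,6-dioxo-1,3-dioxan-5-ylidene)-4-hydroxybut-2-enoate | COC(=O)/C=C/C(O)=C1C(=O)OC(C)(C)OC1=O | intermediate
9 | dimethyl (2E)-4-oxohex-2-enedioate | COC(=O)/C=C/C(=O)CC(=O)OC | intermediate
10 | dimethyl (2E,5Z)-4-oxo-5-{[2,3,5-trimethoxy-6-(methoxycarbonyl)phenyl]methylidene}hex-2-enedioate | COC(=O)/C=C/C(=O)/C(C(=O)OC)=C/c1c(OC)c(OC)cc(OC)c1C(=O)OC | intermediate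
11 | dimethyl (1S,5R)-2-oxo-5-[2,3,5-trimethoxy-6-(methoxycarbonyl)phenyl]cyclopent-3-ene-1,4-dicarboxylate (trans) | COC(=O)C1=CC(=O)[C@@H](C(=O)OC)[C@@H]1c1c(OC)c(OC)cc(OC)c1C(=O)OC | intermediate
12 | dimethyl (1S,5R)-1-hydroxy-2-oxo-5-[2,3,5-trimethoxy-6-(methoxycarbonyl)phenyl]cyclopent-3-ene-1,4-dicarboxylate (OH trans to aryl) | COC(=O)C1=CC(=O)[C@@](C(=O)OC)(O)[C@@H]1c1c(OC)c(OC)cc(OC)c1C(=O)OC | intermediate
13 | (2E,4R)-5-hydroxy-6-methoxy-3-(methoxycarbonyl)-6-oxo-4-[2,3,5-trimethoxy-6-(methoxycarbonyl)phenyl]hex-2-enoic acid (both C5 epimers) | COC(=O)/C(=C/C(=O)O)[C@H](C(O)C(=O)OC)c1c(OC)c(OC)cc(OC)c1C(=O)OC | intermediate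
14 | (2E)-4-methoxy-4-oxo-3-[(3R,4R)-5,6,8-trimethoxy-3-(methoxycarbonyl)-1-oxo-3,4-dihydro-1H-isochromen-4-yl]but-2-enoic acid (cis lactone acid) | COC(=O)/C(=C/C(=O)O)[C@H]1c2c(OC)c(OC)cc(OC)c2C(=O)O[C@H]1C(=O)OC | intermediate (not isolated)
15 | (2E)-4-methoxy-4-oxo-3-[(3S,4R)-5,6,8-trimethoxy-3-(methoxycarbonyl)-1-oxo-3,4-dihydro-1H-isochromen-4-yl]but-2-enoic acid (trans lactone acid) | COC(=O)/C(=C/C(=O)O)[C@H]1c2c(OC)c(OC)cc(OC)c2C(=O)O[C@@H]1C(=O)OC | intermediate
16 | (2E)-4-methoxy-4-oxo-3-[(3S,4R)-5,6,8-trihydroxy-3-(methoxycarbonyl)-1-oxo-3,4-dihydro-1H-isochromen-4-yl]but-2-enoic acid | COC(=O)/C(=C/C(=O)O)[C@H]1c2c(O)c(O)cc(O)c2C(=O)O[C@@H]1C(=O)OC | target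

**Totals**

Total steps: 10. Longest linear sequence: 8 steps (1, 2, 5–10); the keto ester branch (steps 3–4) joins at step 5.

**Steps most likely to fail**

1. Step 6 (key step). The ester-bearing vinyl arm is electron-poor and may slow ionisation and ring closure, the chelating beta-keto ester product may hold back the copper catalyst, and heating to compensate may erode the sense of conrotation. Fallback, setting out from 10: ring closure with a stoichiometric achiral Lewis acid (Sc(OTf)3, LiClO4, ClCH2CH2Cl, 60 °C) should give the racemic trans keto ester, that is 11 together with its mirror image, dimethyl (1R,5S)-2-oxo-5-[2,3,5-trimethoxy-6-(methoxycarbonyl)phenyl]cyclopent-3-ene-1,4-dicarboxylate F1. Hydroxylation as in step 7 then gives 12 together with its mirror image, dimethyl (1R,5S)-1-hydroxy-2-oxo-5-[2,3,5-trimethoxy-6-(methoxycarbonyl)phenyl]cyclopent-3-ene-1,4-dicarboxylate F2. The enantiomers, which can no longer enolise, are separated by preparative chromatography on a chiral stationary phase, and the route is rejoined at 12.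

2. Step 5. Keto ester 9 may condense with itself by Michael addition, or the titanium aldolate may lactonise onto the neighbouring methyl ester (phthalide formation) faster than it dehydrates. Fallback, setting out from 4: an amine–acid-catalysed Knoevenagel condensation (piperidinium acetate, benzene, reflux with water removal) with methyl acetoacetate, which is no Michael acceptor and reacts through the iminium ion, should give methyl (2Z)-3-oxo-2-{[2,3,5-trimethoxy-6-(methoxycarbonyl)phenyl]methylidene}butanoate F3. Soft enolisation (TBSOTf, Et3N, CH2Cl2) gives methyl (2Z)-3-{[tert-butyl(dimethyl)silyl]oxy}-2-{[2,3,5-trimethoxy-6-(methoxycarbonyl)phenyl]methylidene}but-3-enoate F4. A Mukaiyama aldol addition to methyl glyoxylate (BF3·OEt2, CH2Cl2, −78 °C) gives dimethyl (5Z)-2-hydroxy-4-oxo-5-{[2,3,5-trimethoxy-6-(methoxycarbonyl)phenyl]methylidene}hexanedioate F5. Mesylation and elimination (MsCl, Et3N) install the E enoate, and the route is rejoined at 10.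

3. Step 9. The C3 alkoxide may transfer to the wrong ester, leaving a five-membered lactone on the acrylate carbonyl, and slow equilibration at C3 would give base time to attack C4–H. Fallback, setting out from 3: the C3–O2 bond is made to the aryl carboxyl before the five-membered ring is cut.
   - Allyl bromide and K2CO3 in DMF give prop-2-en-1-yl 2-formyl-3,4,6-trimethoxybenzoate F6.
   - The conditions of step 5 give dimethyl (2E,5Z)-4-oxo-5-({2,3,5-trimethoxy-6-[(prop-2-en-1-yloxy)carbonyl]phenyl}methylidene)hex-2-enedioate F7.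
   - The conditions of step 6 give dimethyl (1S,5R)-2-oxo-5-{2,3,5-trimethoxy-6-[(prop-2-en-1-yloxy)carbonyl]phenyl}cyclopent-3-ene-1,4-dicarboxylate F8.
   - Pd(PPh3)4 (cat.) with PhSiH3 in CH2Cl2 frees 2-[(1R,5S)-2,5-bis(methoxycarbonyl)-4-oxocyclopent-2-en-1-yl]-3,4,6-trimethoxybenzoic acid F9.
   - Iodide-catalysed oxidative lactonisation (Bu4NI cat., t-BuOOH, EtOAc; alpha-iodination anti to the aryl group, then displacement by the carboxylate) gives the cis-fused keto lactone F10, in which O2–C1 is closed onto quaternary C3 while C3–C3' is still intact.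
   - LiOH under the conditions of step 8 then cleaves C3–C3' and gives 14 and 15 with the lactone already in place. DBU as in step 9 now only has to epimerise C3, and the route is rejoined at 15.

**Further compounds**

F1 | step 6 | dimethyl (1R,5S)-2-oxo-5-[2,3,5-trimethoxy-6-(methoxycarbonyl)phenyl]cyclopent-3-ene-1,4-dicarboxylate (mirror image of 11) | COC(=O)C1=CC(=O)[C@H](C(=O)OC)[C@H]1c1c(OC)c(OC)cc(OC)c1C(=O)OC
F2 | step 6 | dimethyl (1R,5S)-1-hydroxy-2-oxo-5-[2,3,5-trimethoxy-6-(methoxycarbonyl)phenyl]cyclopent-3-ene-1,4-dicarboxylate (mirror image of 12) | COC(=O)C1=CC(=O)[C@](C(=O)OC)(O)[C@H]1c1c(OC)c(OC)cc(OC)c1C(=O)OC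
F3 | step 5 | methyl (2Z)-3-oxo-2-{[2,3,5-trimethoxy-6-(methoxycarbonyl)phenyl]methylidene}butanoate | CC(=O)/C(C(=O)OC)=C/c1c(OC)c(OC)cc(OC)c1C(=O)OC
F4 | step 5 | methyl (2Z)-3-{[tert-butyl(dimethyl)silyl]oxy}-2-{[2,3,5-trimethoxy-6-(methoxycarbonyl)phenyl]methylidene}but-3-enoate | C=C(O[Si](C)(C)C(C)(C)C)/C(C(=O)OC)=C/c1c(OC)c(OC)cc(OC)c1C(=O)OC
F5 | step 5 | dimethyl (5Z)-2-hydroxy-4-oxo-5-{[2,3,5-trimethoxy-6-(methoxycarbonyl)phenyl]methylidene}hexanedioate (racemic carbinol) | COC(=O)C(O)CC(=O)/C(C(=O)OC)=C/c1c(OC)c(OC)cc(OC)c1C(=O)OC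
F6 | step 9 | prop-2-en-1-yl 2-formyl-3,4,6-trimethoxybenzoate | C=CCOC(=O)c1c(C=O)c(OC)c(OC)cc1OC
F7 | step 9 | dimethyl (2E,5Z)-4-oxo-5-({2,3,5-trimethoxy-6-[(prop-2-en-1-yloxy)carbonyl]phenyl}methylidene)hex-2-enedioate | COC(=O)/C=C/C(=O)/C(C(=O)OC)=C/c1c(OC)c(OC)cc(OC)c1C(=O)OCC=C
F8 | step 9 | dimethyl (1S,5R)-2-oxo-5-{2,3,5-trimethoxy-6-[(prop-2-en-1-yloxy)carbonyl]phenyl}cyclopent-3-ene-1,4-dicarboxylate | COC(=O)C1=CC(=O)[C@@H](C(=O)OC)[C@@H]1c1c(OC)c(OC)cc(OC)c1C(=O)OCC=C
F9 | step 9 | 2-[(1R,5S)-2,5-bis(methoxycarbonyl)-4-oxocyclopent-2-en-1-yl]-3,4,6-trimethoxybenzoic acid | COC(=O)C1=CC(=O)[C@@H](C(=O)OC)[C@@H]1c1c(OC)c(OC)cc(OC)c1C(=O)O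
F10 | step 9 | cis-fused keto lactone (isochromanone lactone closed onto quaternary C3, cyclopentenone ring intact, methyl esters on C3 and Ca) | COC(=O)C1=CC(=O)[C@]2(C(=O)OC)OC(=O)c3c(OC)cc(OC)c(OC)c3[C@H]12
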